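**Plan**

- Numbering: C1 (tiglate carbon)–C2=C3(Me)–C4H2–C5 (aroyloxy carbon)–C6(H)–C7(Me) form seven-membered ring A; C6–C7–C8–C9–C10 form five-membered ring B, with OH and i-Pr on C10.
- Enabling feature: in ring A the C2=C3 alkene lies one methylene (C4) away from the C5 oxygen, a masked β,γ-unsaturated C5 ketone. The retrosynthesis cuts the two ester C–O bonds, returns C5 to the ketone, then cuts C3–C4 into a C5 methyl-ketone enolate and a (Z)-C3 vinyl iodide held cis on ring B.
- Further cuts: C1–C2 (propynyl addition to a C1 acyl group), C10–i-Pr, and C6–C5 with C7–CH3 (conjugate addition/aldol on a cyclopentenone ester that already contains ring B).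
- Forward: ring B is purchased; methyl conjugate addition/aldol/lactonization, i-Pr addition, lactone opening, ynone reduction and hydroalumination–iodination build the two arms; palladium closes ring A at C3–C4; reduction and two acylations finish.
- Stereochemistry: C7 from the chiral copper catalyst; C6 from the cis-fused lactone; C10 by convex-face addition; C1 by (S,S)-ruthenium transfer hydrogenation; Z geometry by trans-hydroalumination; C5 by O10-directed hydride delivery.

Key step: step 11

Assumption: C5 in compounds 5–18 is a temporary carbinol centre that is oxidized in step 9; the anti-aldol (5S) epimer is drawn, and any 5R epimer from step 1 is expected to follow the same steps and converge at ketone 19.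

**Route**

Step 1
Reactants: 1 methyl 3-oxocyclopent-1-ene-1-carboxylate; 2 dimethylzinc; 3 acetaldehyde
Product: 6 cis-fused keto lactone (5S,6S,7R), via zinc enolate 4 (not isolated), via zinc aldolate 5 (not isolated)
Conditions: Me2Zn (3 equiv), Cu(OTf)2 (2.5 mol %), chiral sulfonate-bearing imidazolinium salt derived from 1,2-diphenylethylenediamine (NHC precursor, 2.5 mol %), Et2O, −30 °C; then MeCHO, −78 → 0 °C; aq NH4Cl; PPTS (cat.), CH2Cl2, rt
Reagents that add atoms: none
Why: Copper–NHC-catalysed asymmetric conjugate addition of a dialkylzinc to a β-alkoxycarbonyl cycloalkenone should set the C7 quaternary centre (7R, ligand antipode chosen for that face), the regiodefined zinc enolate then undergoes a Zimmerman–Traxler aldol addition at C6, and because only the aldolate cis to the ester can lactonize while the aldol step is reversible, the material should funnel into the cis-fused lactone with C5 and C1 on the same face of ring B.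

Step 2
Reactants: 6 cis-fused keto lactone; 7 isopropylmagnesium chloride
Product: 8 hydroxy lactone (5S,6S,7R,10R)
Conditions: i-PrMgCl, CeCl3 (anhydrous), THF, −78 °C
Reagents that add atoms: none
Why: Organocerium (Imamoto) 1,2-addition, which is faster at the ketone than at the lactone and suppresses enolization, should occur on the convex face of the cis-bicyclo[3.3.0] system and anti to the C6–C5 bond, placing i-Pr cis to H6 and the new hydroxyl cis to both arms (10R).

Step 3
Reactants: 8 hydroxy lactone
Product: 10 bis(triethylsilyl) Weinreb amide, via dihydroxy Weinreb amide 9 (not isolated)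
Conditions: MeNH(OMe)·HCl, AlMe3, CH2Cl2, 0 °C → rt; then TESOTf, 2,6-lutidine, CH2Cl2, −78 → 0 °C
Reagents that add atoms: N,O-dimethylhydroxylamine hydrochloride, CNOC.Cl; triethylsilyl trifluoromethanesulfonate, CC[Si](CC)(CC)OS(=O)(=O)C(F)(F)F
Why: Weinreb aminolysis of the lactone with the dimethylaluminium amide frees O5 and turns C1 into an acyl donor that stops at the ketone stage, and immediate silylation of both hydroxyls blocks relactonization without touching a stereocentre.

Step 4
Reactants: 10 bis(triethylsilyl) Weinreb amide; 11 1-propynylmagnesium bromide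
Product: 13 ynone, via magnesium hemiaminal adduct 12 (not isolated)
Conditions: THF, 0 °C → rt; aq NH4Cl
Reagents that add atoms: none
Why: Weinreb ketone synthesis, in which the chelated tetrahedral adduct survives until work-up so that exactly one propynyl group (C2, C3 and the C3 methyl) is attached to C1.

Step 5
Reactants: 13 ynone
Product: 14 (1S)-propargylic alcohol
Conditions: Ru[(S,S)-TsNCH(Ph)CH(Ph)NH](p-cymene) (2 mol %), i-PrOH, rt
Reagents that add atoms: none
Why: Noyori asymmetric transfer hydrogenation of an alkynyl ketone is reagent-controlled, the (S,S) catalyst being expected to give the (1S)-carbinol (the spatial arrangement required at C1) regardless of the adjacent quaternary centre, while silyl ethers are unaffected.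

Step 6
Reactants: 14 (1S)-propargylic alcohol
Product: 16 (Z)-iodo allylic alcohol, via cyclic vinylalanate 15 (not isolated)
Conditions: NaAlH2(OCH2CH2OMe)2, THF, 0 °C → rt; EtOAc; then I2, THF, −78 → 0 °C
Reagents that add atoms: iodine, [I][I]
Why: Hydroxyl-directed trans-hydroalumination of the propargylic alcohol puts hydride on C2 and aluminium on C3 in a five-membered alanate, and iodinolysis with retention should give the Z iodide (C1 and I cis) needed for the ring alkene, with C1 unchanged in space (its descriptor becomes R only because the priorities change).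

Step 7
Reactants: 16 (Z)-iodo allylic alcohol
Product: 17 C1 tert-butyldimethylsilyl ether
Conditions: TBSOTf, 2,6-lutidine, CH2Cl2, −78 → 0 °C
Reagents that add atoms: tert-butyldimethylsilyl trifluoromethanesulfonate, CC(C)(C)[Si](C)(C)OS(=O)(=O)C(F)(F)F
Why: Silylation of a hindered secondary alcohol with a silyl triflate and a non-nucleophilic base, under which the vinyl iodide and the triethylsilyl ethers are inert.

Step 8
Reactants: 17 C1 tert-butyldimethylsilyl ether
Product: 18 C5 alcohol
Conditions: PPTS (cat.), MeOH/CH2Cl2, 0 °C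
Reagents that add atoms: none
Why: Acid-catalysed methanolysis distinguishes silyl ethers by steric access, so the secondary triethylsilyl ether at C5 should cleave well before the tertiary one at C10 and the tert-butyldimethylsilyl ether at C1.

Step 9
Reactants: 18 C5 alcohol
Product: 19 C5 methyl ketone
Conditions: Dess–Martin periodinane, NaHCO3, CH2Cl2, 0 °C → rt
Reagents that add atoms: none
Why: Dess–Martin oxidation under buffered, non-enolizing conditions removes the temporary C5 stereocentre without epimerizing C6.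

Step 10
Reactants: 19 C5 methyl ketone
Product: 21 trimethylsilyl enol ether (cyclization precursor), via lithium enolate 20 (not isolated)
Conditions: LiN(SiMe3)2, Me3SiCl, Et3N, THF, −78 °C
Reagents that add atoms: chlorotrimethylsilane, C[Si](C)(C)Cl
Why: Kinetic enolization of the methyl ketone occurs at the methyl group C4 because C6 is a methine between two fully substituted carbons, O-silylation fixes the terminal enolate, and the silylamide base is too weak to dehydrohalogenate the vinyl iodide.

Step 11
Reactants: 21 trimethylsilyl enol ether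
Product: 23 bicyclic β,γ-unsaturated C5 ketone, via tributyltin enolate 22 (not isolated)
Conditions: Pd2(dba)3 (5 mol %), P(t-Bu)3 (20 mol %), Bu3SnF (1.5 equiv), toluene (0.005 M), 80 °C
Reagents that add atoms: none
Why: Zerovalent palladium inserts into the C3–I bond with retention of the Z geometry, Bu3SnF converts the silyl enol ether into tin enolate 22 with loss of Me3SiF, the enolate is transferred to divalent palladium and binds through C4, and reductive elimination forms C3–C4 and regenerates zerovalent palladium. The closest known reaction type is the palladium-catalysed α-arylation and α-alkenylation of ketones through silyl enol ethers or tin enolates, together with intramolecular vinyl halide–ketone enolate couplings that close five- and six-membered rings. Ring A closes as a seven-membered ring by C–C reductive elimination from an eight-membered C,C-palladacycle, with both the C2=C3 alkene and the C4–C5 enolate unit endocyclic, and high dilution is used to suppress intermolecular coupling. No stereocentre is formed, and C1, C6, C7 and C10 should be untouched under these neutral conditions. The step needs C4-versus-C6 regioselectivity, secured by the preformed terminal enol ether, and a cis ring alkene, secured by the Z iodide; the cis arrangement of the two arms on ring B, fixed at the lactone stage, keeps C3 and C4 within reach. The silylated O10 prevents retro-aldol cleavage and proton quench of the tin enolate, and the absence of strong base should keep the β,γ-enone out of conjugation.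

Step 12
Reactants: 23 bicyclic β,γ-unsaturated C5 ketone
Product: 24 C10 hydroxy ketone
Conditions: HF·pyridine, pyridine, THF, 0 °C
Reagents that add atoms: none
Why: Buffered fluoride desilylation should cleave the triethylsilyl ether ahead of the hindered tert-butyldimethylsilyl ether at C1 and avoids base that could conjugate the β,γ-enone or open the β-hydroxy ketone by retro-aldol reaction.

Step 13
Reactants: 24 C10 hydroxy ketone
Product: 26 anti-1,3-diol (5S), via alkoxyborohydride 25 (not isolated)
Conditions: Me4NBH(OAc)3, AcOH/MeCN, −30 → −20 °C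
Reagents that add atoms: none
Why: Evans–Saksena hydroxyl-directed reduction, in which the C10 hydroxyl exchanges onto boron and delivers hydride intramolecularly to the face of the C5 carbonyl on which O10 lies, so the new C5–O bond should end up trans to C10–O and cis to H6 (5S).

Step 14
Reactants: 26 anti-1,3-diol; 27 4-acetoxybenzoyl chloride
Product: 28 C5 4-acetoxybenzoate
Conditions: Et3N, DMAP (cat.), CH2Cl2, 0 °C → rt
Reagents that add atoms: none
Why: DMAP-catalysed acylation with an acid chloride takes the only free secondary hydroxyl (C5), the tertiary C10 hydroxyl being unreactive, and leaves the C5 configuration unchanged.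

Step 15
Reactants: 28 C5 4-acetoxybenzoate
Product: 29 C1 allylic alcohol
Conditions: HF·pyridine, THF, 0 °C → rt
Reagents that add atoms: none
Why: Desilylation with HF·pyridine removes the C1 silyl ether under mildly acidic conditions that spare the alkyl benzoate and the aryl acetate.

Step 16
Reactants: 29 C1 allylic alcohol; 30 tiglic acid
Product: 32 C1 tiglate, via mixed anhydride 31 (not isolated)
Conditions: 2,4,6-Cl3C6H2COCl, Et3N, toluene, rt; then 29, DMAP, toluene, 60 °C
Reagents that add atoms: none
Why: Yamaguchi esterification through the 2,4,6-trichlorobenzoic mixed anhydride acylates hindered secondary alcohols with retention at C1 and without E-to-Z scrambling of the 2-methylbut-2-enoyl group, while the tertiary hydroxyl stays free.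

Step 17
Reactants: 32 C1 tiglate
Product: 33 target compound
Conditions: pyrrolidine (2 equiv), CH2Cl2, 0 °C → rt
Reagents that add atoms: none
Why: Aminolysis of an aryl acetate, the phenolic ester being far more electrophilic than the hindered tiglate and the alkyl benzoate, so only the acetyl group should be transferred to the amine.

**Compound list**

1 | methyl 3-oxocyclopent-1-ene-1-carboxylate | COC(=O)C1=CC(=O)CC1 | starting material
2 | dimethylzinc | C[Zn]C | starting material
3 | acetaldehyde | CC=O | starting material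
4 | methylzinc enolate (C6=C10) of methyl (1R)-1-methyl-3-oxocyclopentane-1-carboxylate | C[Zn]OC1=C[C@](C)(C(=O)OC)CC1 | intermediate (not isolated)
5 | methylzinc aldolate, methyl (1R,2S)-1-methyl-2-[(1S)-1-(methylzinciooxy)ethyl]-3-oxocyclopentane-1-carboxylate | C[C@H](O[Zn]C)[C@@H]1[C@](C)(C(=O)OC)CCC1=O | intermediate (not isolated)
6 | (3S,3aS,6aR)-3,6a-dimethyltetrahydro-1H-cyclopenta[c]furan-1,4(3H)-dione (route numbering 5S,6S,7R; lactone C1(=O)–O–C5, ketone C10) | C[C@H]2[C@@H]1[C@](C)(C(=O)O2)CCC1=O | intermediate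
7 | isopropylmagnesium chloride | CC(C)[Mg]Cl | starting material
8 | (3S,3aS,4R,6aR)-4-hydroxy-3,6a-dimethyl-4-(propan-2-yl)hexahydro-1H-cyclopenta[c]furan-1-one | C[C@H]2[C@@H]1[C@](C)(C(=O)O2)CC[C@@]1(O)C(C)C | intermediate
9 | (1R,2S,3R)-3-hydroxy-2-[(1S)-1-hydroxyethyl]-N-methoxy-N,1-dimethyl-3-(propan-2-yl)cyclopentane-1-carboxamide | C[C@H](O)[C@@H]1[C@](C)(C(=O)N(C)OC)CC[C@@]1(O)C(C)C | intermediate (not isolated)
10 | (1R,2S,3R)-N-methoxy-N,1-dimethyl-3-(propan-2-yl)-3-[(triethylsilyl)oxy]-2-{(1S)-1-[(triethylsilyl)oxy]ethyl}cyclopentane-1-carboxamide | C[C@H](O[Si](CC)(CC)CC)[C@@H]1[C@](C)(C(=O)N(C)OC)CC[C@@]1(O[Si](CC)(CC)CC)C(C)C | intermediate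
11 | 1-propynylmagnesium bromide | CC#C[Mg]Br | starting material
12 | bromomagnesium alkoxide of the N-methoxy-N-methyl hemiaminal from propynyl addition to C1 of 10 | C[C@H](O[Si](CC)(CC)CC)[C@@H]1[C@](C)(C(O[Mg]Br)(C#CC)N(C)OC)CC[C@@]1(O[Si](CC)(CC)CC)C(C)C | intermediate (not isolated)
13 | 1-[(1R,2S,3R)-1-methyl-3-(propan-2-yl)-3-[(triethylsilyl)oxy]-2-{(1S)-1-[(triethylsilyl)oxy]ethyl}cyclopentyl]but-2-yn-1-one | C[C@H](O[Si](CC)(CC)CC)[C@@H]1[C@](C)(C(=O)C#CC)CC[C@@]1(O[Si](CC)(CC)CC)C(C)C | intermediate
14 | (1S)-1-[(1R,2S,3R)-1-methyl-3-(propan-2-yl)-3-[(triethylsilyl)oxy]-2-{(1S)-1-[(triethylsilyl)oxy]ethyl}cyclopentyl]but-2-yn-1-ol | C[C@H](O[Si](CC)(CC)CC)[C@@H]1[C@](C)([C@H](O)C#CC)CC[C@@]1(O[Si](CC)(CC)CC)C(C)C | intermediate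
15 | sodium salt of the five-membered alkoxy(vinyl)alanate (O1–Al–C3=C2–C1 ring, two 2-methoxyethoxy ligands on Al) | C[C@H](O[Si](CC)(CC)CC)[C@@H]1[C@](C)([C@@H]2O[Al-](OCCOC)(OCCOC)C(C)=C2)CC[C@@]1(O[Si](CC)(CC)CC)C(C)C.[Na+] | intermediate (not isolated)
16 | (1R,2Z)-3-iodo-1-[(1R,2S,3R)-1-methyl-3-(propan-2-yl)-3-[(triethylsilyl)oxy]-2-{(1S)-1-[(triethylsilyl)oxy]ethyl}cyclopentyl]but-2-en-1-ol | C[C@H](O[Si](CC)(CC)CC)[C@@H]1[C@](C)([C@H](O)/C=C(/C)I)CC[C@@]1(O[Si](CC)(CC)CC)C(C)C | intermediate
17 | C1 tert-butyldimethylsilyl ether of 16 | C[C@H](O[Si](CC)(CC)CC)[C@@H]1[C@](C)([C@H](O[Si](C)(C)C(C)(C)C)/C=C(/C)I)CC[C@@]1(O[Si](CC)(CC)CC)C(C)C | intermediate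
18 | (1S)-1-[(1S,2R,5R)-2-{(1R,2Z)-1-[(tert-butyldimethylsilyl)oxy]-3-iodobut-2-en-1-yl}-2-methyl-5-(propan-2-yl)-5-[(triethylsilyl)oxy]cyclopentyl]ethan-1-ol | C[C@H](O)[C@@H]1[C@](C)([C@H](O[Si](C)(C)C(C)(C)C)/C=C(/C)I)CC[C@@]1(O[Si](CC)(CC)CC)C(C)C | intermediate
19 | methyl ketone obtained by oxidizing C5 of 18 (acetyl on C6; 1R,6R,7R,10R by route numbering) | CC(=O)[C@@H]1[C@](C)([C@H](O[Si](C)(C)C(C)(C)C)/C=C(/C)I)CC[C@@]1(O[Si](CC)(CC)CC)C(C)C | intermediate
20 | lithium enolate of 19 at C4=C5 | C=C(O[Li])[C@@H]1[C@](C)([C@H](O[Si](C)(C)C(C)(C)C)/C=C(/C)I)CC[C@@]1(O[Si](CC)(CC)CC)C(C)C | intermediate (not isolated)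
21 | trimethylsilyl enol ether of 19 at C4=C5 (1-(trimethylsilyloxy)ethenyl on C6; C1 OTBS Z-iodobutenyl arm and methyl on C7; OTES and i-Pr on C10) | C=C(O[Si](C)(C)C)[C@@H]1[C@](C)([C@H](O[Si](C)(C)C(C)(C)C)/C=C(/C)I)CC[C@@]1(O[Si](CC)(CC)CC)C(C)C | intermediate
22 | tributyltin enolate corresponding to 21 | C=C(O[Sn](CCCC)(CCCC)CCCC)[C@@H]1[C@](C)([C@H](O[Si](C)(C)C(C)(C)C)/C=C(/C)I)CC[C@@]1(O[Si](CC)(CC)CC)C(C)C | intermediate (not isolated)
23 | (3R,3aR,8R,8aR)-8-[(tert-butyldimethylsilyl)oxy]-6,8a-dimethyl-3-(propan-2-yl)-3-[(triethylsilyl)oxy]-2,3,3a,5,8,8a-hexahydroazulen-4(1H)-one | CC(C)(C)[Si](C)(C)O[C@@H]1C=C(C)CC(=O)[C@@H]2[C@@]1(C)CC[C@@]2(O[Si](CC)(CC)CC)C(C)C | intermediate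
24 | (3R,3aR,8R,8aR)-8-[(tert-butyldimethylsilyl)oxy]-3-hydroxy-6,8a-dimethyl-3-(propan-2-yl)-2,3,3a,5,8,8a-hexahydroazulen-4(1H)-one | CC(C)(C)[Si](C)(C)O[C@@H]1C=C(C)CC(=O)[C@@H]2[C@@]1(C)CC[C@@]2(O)C(C)C | intermediate
25 | tetramethylammonium salt of the O10-bound diacetoxyborohydride of 24 | CC(C)(C)[Si](C)(C)O[C@@H]1C=C(C)CC(=O)[C@@H]2[C@@]1(C)CC[C@@]2(O[BH-](OC(C)=O)OC(C)=O)C(C)C.C[N+](C)(C)C | intermediate (not isolated)
26 | (3R,3aS,4S,8R,8aR)-8-[(tert-butyldimethylsilyl)oxy]-6,8a-dimethyl-3-(propan-2-yl)-1,2,3,3a,4,5,8,8a-octahydroazulene-3,4-diol | CC(C)(C)[Si](C)(C)O[C@@H]1C=C(C)C[C@H](O)[C@@H]2[C@@]1(C)CC[C@@]2(O)C(C)C | intermediate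
27 | 4-acetoxybenzoyl chloride | CC(=O)Oc1ccc(cc1)C(Cl)=O | starting material
28 | (3R,3aS,4S,8R,8aR)-8-[(tert-butyldimethylsilyl)oxy]-3-hydroxy-6,8a-dimethyl-3-(propan-2-yl)-1,2,3,3a,4,5,8,8a-octahydroazulen-4-yl 4-(acetyloxy)benzoate | CC(C)(C)[Si](C)(C)O[C@@H]1C=C(C)C[C@H](OC(=O)c2ccc(OC(C)=O)cc2)[C@@H]2[C@@]1(C)CC[C@@]2(O)C(C)C | intermediate
29 | (3R,3aS,4S,8R,8aR)-3,8-dihydroxy-6,8a-dimethyl-3-(propan-2-yl)-1,2,3,3a,4,5,8,8a-octahydroazulen-4-yl 4-(acetyloxy)benzoate | O[C@@H]1C=C(C)C[C@H](OC(=O)c2ccc(OC(C)=O)cc2)[C@@H]2[C@@]1(C)CC[C@@]2(O)C(C)C | intermediate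
30 | tiglic acid, (2E)-2-methylbut-2-enoic acid | C/C=C(\C)C(=O)O | starting material
31 | (2E)-2-methylbut-2-enoic 2,4,6-trichlorobenzoic anhydride | C/C=C(\C)C(=O)OC(=O)c1c(Cl)cc(Cl)cc1Cl | intermediate (not isolated)
32 | (3R,3aS,4S,8R,8aR)-3-hydroxy-6,8a-dimethyl-8-{[(2E)-2-methylbut-2-enoyl]oxy}-3-(propan-2-yl)-1,2,3,3a,4,5,8,8a-octahydroazulen-4-yl 4-(acetyloxy)benzoate | C/C=C(\C)C(=O)O[C@@H]1C=C(C)C[C@H](OC(=O)c2ccc(OC(C)=O)cc2)[C@@H]2[C@@]1(C)CC[C@@]2(O)C(C)C | intermediate
33 | (3R,3aS,4S,8R,8aR)-3-hydroxy-6,8a-dimethyl-8-{[(2E)-2-methylbut-2-enoyl]oxy}-3-(propan-2-yl)-1,2,3,3a,4,5,8,8a-octahydroazulen-4-yl 4-hydroxybenzoate (route numbering 1R,5S,6S,7R,10R) | C/C=C(\C)C(=O)O[C@@H]1C=C(C)C[C@H](OC(=O)c2ccc(O)cc2)[C@@H]2[C@@]1(C)CC[C@@]2(O)C(C)C | target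

**Totals and risks**

Total step count: 17. Longest linear sequence: 17 steps (from 1).

Steps most likely to fail:

Step 11. Reductive elimination from the eight-membered palladacycle may be slow, so proto-deiodination or intermolecular coupling could outrun the seven-membered closure. Fallback: setting out from 21, hydroboration of the enol ether double bond with 9-BBN (THF, rt) gives the C4 alkylborane F1. An intramolecular B-alkyl Suzuki–Miyaura coupling (PdCl2(dppf), AsPh3, Cs2CO3, DMF/THF/H2O, high dilution) then joins C4 to the C3 iodide and gives the ring-closed C5 silyl ether F2 with the same C3–C4 bond. K2CO3/MeOH frees the C5 alcohol F3 (epimer mixture), and Dess–Martin oxidation returns to the route at 23.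

Step 1. Facial discrimination by the copper catalyst on the five-membered keto ester may be insufficient, leaving material of low enantiomeric purity. Fallback: setting out from 1, Me2CuLi (THF, −78 °C) followed by acetaldehyde and the same lactonization gives the lactone as a racemate, 6 together with its mirror image F4. Steps 2–4 carry the racemate forward, so that the mirror-image hydroxy lactone F5, the mirror-image Weinreb amide F6 and the mirror-image ynone F7 accompany 8, 10 and 13. The reagent-controlled transfer hydrogenation of step 5 then converts the two ynone enantiomers into diastereomeric (1S)-carbinols, 14 and the diastereomeric carbinol F8, which are separated by chromatography; the route is rejoined at 14.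

Step 2. Enolization or β-hydride reduction of the hindered ketone may outrun addition of the secondary alkyl group. Fallback: setting out from 6, isopropenylmagnesium bromide with CeCl3 (THF, −78 °C), a smaller sp2 nucleophile with no transferable β-hydrogen, should add on the same convex face to give the isopropenyl carbinol F9. Hydrogenation of its 1,1-disubstituted alkene (H2, PtO2, EtOAc) returns to the route at 8.

**Further compounds**

F1 | step 11 | B-alkyl-9-BBN adduct of 21 (boron on C4, trimethylsilyloxy on C5) | C[Si](C)(C)OC(CB2C3CCCC2CCC3)[C@@H]1[C@](C)([C@H](O[Si](C)(C)C(C)(C)C)/C=C(/C)I)CC[C@@]1(O[Si](CC)(CC)CC)C(C)C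
F2 | step 11 | ring-closed C5 trimethylsilyl ether (C5 epimers; C1 OTBS, C10 OTES) | CC(C)(C)[Si](C)(C)O[C@@H]1C=C(C)CC(O[Si](C)(C)C)[C@@H]2[C@@]1(C)CC[C@@]2(O[Si](CC)(CC)CC)C(C)C
F3 | step 11 | ring-closed C5 alcohol (C5 epimers; C1 OTBS, C10 OTES) | CC(C)(C)[Si](C)(C)O[C@@H]1C=C(C)CC(O)[C@@H]2[C@@]1(C)CC[C@@]2(O[Si](CC)(CC)CC)C(C)C
F4 | step 1 | mirror image of keto lactone 6 | C[C@@H]2[C@H]1[C@@](C)(C(=O)O2)CCC1=O
F5 | step 1 | mirror image of hydroxy lactone 8 | C[C@@H]2[C@H]1[C@@](C)(C(=O)O2)CC[C@]1(O)C(C)C
F6 | step 1 | mirror image of Weinreb amide 10 | C[C@@H](O[Si](CC)(CC)CC)[C@H]1[C@@](C)(C(=O)N(C)OC)CC[C@]1(O[Si](CC)(CC)CC)C(C)C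
F7 | step 1 | mirror image of ynone 13 | C[C@@H](O[Si](CC)(CC)CC)[C@H]1[C@@](C)(C(=O)C#CC)CC[C@]1(O[Si](CC)(CC)CC)C(C)C
F8 | step 1 | (1S)-carbinol from F7, diastereomer of 14 | C[C@@H](O[Si](CC)(CC)CC)[C@H]1[C@@](C)([C@H](O)C#CC)CC[C@]1(O[Si](CC)(CC)CC)C(C)C
F9 | step 2 | isopropenyl analogue of hydroxy lactone 8 | C[C@H]2[C@@H]1[C@](C)(C(=O)O2)CC[C@@]1(O)C(C)=C
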